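| flask | electrophile | nucleophile | remark | time |
|---|---|---|---|---|
| noon | 20 mM | 2.8 mM | run made earlier |  |
| winter | 31 mM | 16 mM | run made earlier |  |
| Sunday's | 20 mM | 5.00 mM |  | 2.5 d |
| Wednesday's | 60 mM | 10.0 mM |  | 2.5 d |
| Thursday's | 20 mM | 16.0 mM |  | 2.5 d |
| Saturday's | 20 mM | 4.00 mM |  | 2.5 d |
| Monday's | 10 mM | 25.0 mM |  | 2.5 d |

| run | time / h | target / % |
|---|---|---|
| noon | 3.00 | 13 |
| noon | 6.00 | 16 |
| noon | 10.0 | 13 |
| noon | 15.0 | 11 |
| noon | 25.0 | 18 |
| noon | 40.0 | 17 |
| winter | 3.00 | 42 |
| winter | 6.00 | 50 |
| winter | 12.0 | 52 |
| winter | 20.0 | 49 |
| winter | 40.0 | 55 |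

(scatter of a reading: 2 percentage points)



1. ranking by amount of target, in percent of the electrophile charged, from high to low, at 2.5 d (Sunday's / Wednesday's / Thursday's / Saturday's / Monday's)
2. the amount of target, in percent of the electrophile charged of the flask you put first, at 2.5 d
3. the amount of target, in percent of the electrophile charged of the flask you put last, at 2.5 d

**Small charge.** A small charge of nucleophile, 2.8 mM against 20 mM of electrophile, went into the noon run, and its target readings average 14.7% of the electrophile charged. The charge ratio of that run, nucleophile over electrophile, was 14.0%. In the winter run the ratio was 51.6%, and the readings after the first average 51.5%. So I read one electrophile used per nucleophile, with nucleophile as the limiting reagent in both runs.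

**Time.** At its first reading, 3.00 h, the target reading of the winter run, counted one for one, put 18.6% of its nucleophile still unreacted. The asked 2.5 d is much longer, so I reckoned with the two charges and not with the clock.

**Two charges.** Monday's has 2.50, the equivalents of nucleophile per electrophile charged. That is above one, so electrophile is limiting there and my ceiling is 100%. Wednesday's ratio, 16.7%, is the lowest.

**The forecast.** It gave Monday's > Thursday's > Sunday's > Saturday's > Wednesday's, with 92% on top and 16.7% at the bottom. On Monday's it wrote “Target could be lost to further reaction” and shaded its number, and my ceiling stands 8 percentage points higher.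

**The flask.** The order came out as Monday's > Thursday's > Sunday's > Saturday's > Wednesday's, with Monday's at 99.5% and Wednesday's at 16.6%.

    acid set free + target → side product (k = 0.0440 M⁻¹ min⁻¹)
    nucleophile + acid set free ⇌ protonated nucleophile, settled at all times (K = 19000 M⁻¹)
    acid set free → by-product carried off (k = 0.0550 min⁻¹)
    electrophile + nucleophile → acid set free + target (k = 8.50 M⁻¹ min⁻¹)

Monday's held 0.538% of side product, in percent of the electrophile charged, at 2.50 d, and the ceiling from 2.50 equivalents stands 0.50 points above its target.

**Neighbour flask.** With 40 mM of electrophile and Monday's nucleophile, the equivalents fall to 0.625, so I expect 62.5% of target and 37.5% of the electrophile left. That neighbour gave 61.6% of target, with 38% of its electrophile left.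

The data are simulated on assumed constants; noise was put on by code.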